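## Retrosynthetic overview

1. Target 20 ⇐ acetonide/tert-butyl ester 19 by acidolysis; the C2–C1′ diene bond comes from a Suzuki coupling of α-iodoenone 13 with alkenylboronate 18, made from (R)-propylene oxide.
2. 13 ⇐ β-bromoenone 9: C3–CH2OH by Stille coupling, the (E)-enoate by cross-metathesis of the C6-allyl group with tert-butyl methacrylate.
3. The C6–allyl bond and the C1 ketone come together from a Claisen rearrangement of allyl dienyl ether 6 (vinyl epoxide 3 + allyl alcohol, then dehydration). C6 is then turned cis to O-5 by kinetic protonation under control of the acetonide.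
4. Rings: the carbocycle with C4 and C5 is bought in diol 1. Only a temporary dioxolane (step 1) and an oxirane (step 2, opened in step 3) are formed.

Assumption: the bromobenzene cis-dihydrodiol 1 and (R)-propylene oxide 14 are taken as the commercial chiral starting materials.
Ring locants in the text follow the target enone: C1 = C=O, C2 (heptenyl), C3 (CH2OH), C4/C5 (OH), C6 (butenoic acid chain).

## Route

Step 1
Reactants: 1 (1S,2S)-3-bromocyclohexa-3,5-diene-1,2-diol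
Product: 2 (3aS,7aS)-4-bromo-2,2-dimethyl-3a,7a-dihydro-1,3-benzodioxole
Conditions: 2,2-dimethoxypropane, p-TsOH (cat.), acetone, 0 °C → rt
Reagents that add atoms: 2,2-dimethoxypropane COC(C)(C)OC
Why: Acid-catalysed acetonide formation (transketalisation) on the cis-diol touches no stereocentre and blocks one face of the ring for the later substrate-controlled steps.

Step 2
Reactants: 2 (3aS,7aS)-4-bromo-2,2-dimethyl-3a,7a-dihydro-1,3-benzodioxole
Product: 3 (3aS,5aR,6aR,6bS)-4-bromo-2,2-dimethyl-3a,5a,6a,6b-tetrahydrooxireno[2',3':3,4]benzo[1,2-d][1,3]dioxole (oxirane trans to the dioxolane)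
Conditions: mCPBA, CH2Cl2, 0 °C → rt
Reagents that add atoms: mCPBA OOC(=O)c1cccc(Cl)c1
Why: Prilezhaev epoxidation takes the electron-richer disubstituted alkene (not the vinyl bromide) from the face anti to the acetonide.

Step 3
Reactants: 3 (the anti vinyl epoxide above); 4 prop-2-en-1-ol (allyl alcohol)
Product: 5 (3aS,4R,5S,7aS)-7-bromo-2,2-dimethyl-5-(prop-2-en-1-yloxy)-3a,4,5,7a-tetrahydro-1,3-benzodioxol-4-ol
Conditions: 4 (5 equiv), BF3·OEt2 (10 mol %), CH2Cl2, −30 °C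
Reagents that add atoms: none
Why: Lewis-acid-catalysed SN2 opening of the vinyl oxirane at the allylic carbon with inversion puts the allyloxy group on the future C1 and leaves a trans hydroxyl on C6.

Step 4
Reactants: 5 (3aS,4R,5S,7aS)-7-bromo-2,2-dimethyl-5-(prop-2-en-1-yloxy)-3a,4,5,7a-tetrahydro-1,3-benzodioxol-4-ol
Product: 7 (3aS,4S,7aS)-7-bromo-2,2-dimethyl-4-(prop-2-en-1-yl)-3a,7a-dihydro-1,3-benzodioxol-5(4H)-one (allyl trans to the dioxolane), via (3aS,7aS)-4-bromo-2,2-dimethyl-6-(prop-2-en-1-yloxy)-3a,7a-dihydro-1,3-benzodioxole 6 (not isolated)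
Conditions: Burgess reagent, PhMe, 70 °C; then 150 °C (sealed tube)
Reagents that add atoms: none
Why: Burgess syn-elimination (Ei) takes the allylic cis β-hydrogen on the allyloxy carbon to give the allyl dienyl ether, whose Claisen [3,3]-sigmatropic rearrangement forms the C6–allyl bond on the convex face (anti to the acetonide) and unveils the C1 ketone as a β-bromoenone.

Step 5
Reactants: 7 (3aS,4S,7aS)-7-bromo-2,2-dimethyl-4-(prop-2-en-1-yl)-3a,7a-dihydro-1,3-benzodioxol-5(4H)-one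
Product: 9 (3aS,4R,7aS)-7-bromo-2,2-dimethyl-4-(prop-2-en-1-yl)-3a,7a-dihydro-1,3-benzodioxol-5(4H)-one (allyl cis to the dioxolane), via lithium (3aS,7aS)-7-bromo-2,2-dimethyl-4-(prop-2-en-1-yl)-3a,7a-dihydro-1,3-benzodioxol-5-olate 8 (not isolated)
Conditions: LDA, THF, −78 °C; then 2,6-di-tert-butyl-4-methylphenol (BHT) in THF, −78 °C
Reagents that add atoms: none
Why: α′-Deprotonation gives the planar cross-conjugated lithium dienolate, and kinetic protonation by the bulky phenol from the convex face (anti to the acetonide) pushes the allyl group cis to O-5 as in the target (substrate-controlled epimerisation; recovered 7 is recycled).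

Step 6
Reactants: 9 (3aS,4R,7aS)-7-bromo-2,2-dimethyl-4-(prop-2-en-1-yl)-3a,7a-dihydro-1,3-benzodioxol-5(4H)-one; 10 tert-butyl 2-methylprop-2-enoate (tert-butyl methacrylate)
Product: 11 tert-butyl (2E)-4-[(3aS,4R,7aS)-7-bromo-2,2-dimethyl-5-oxo-3a,4,5,7a-tetrahydro-1,3-benzodioxol-4-yl]-2-methylbut-2-enoate
Conditions: Hoveyda–Grubbs II (5 mol %), 10 (10 equiv), CH2Cl2, 40 °C
Reagents that add atoms: none
Why: Olefin cross-metathesis of the terminal alkene with the methacrylate gives the trisubstituted (E)-enoate, while the vinyl bromide and enone are inert and the neutral medium leaves C6 untouched.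

Step 7
Reactants: 11 tert-butyl (2E)-4-[(3aS,4R,7aS)-7-bromo-2,2-dimethyl-5-oxo-3a,4,5,7a-tetrahydro-1,3-benzodioxol-4-yl]-2-methylbut-2-enoate
Product: 12 tert-butyl (2E)-4-[(3aS,4R,7aR)-7-(hydroxymethyl)-2,2-dimethyl-5-oxo-3a,4,5,7a-tetrahydro-1,3-benzodioxol-4-yl]-2-methylbut-2-enoate
Conditions: Bu3SnCH2OH, Pd(PPh3)4 (5 mol %), 1,4-dioxane, 90 °C
Reagents that add atoms: (tributylstannyl)methanol CCCC[Sn](CCCC)(CCCC)CO
Why: Stille (Migita–Kosugi) hydroxymethylation of the β-bromoenone under neutral conditions installs the C3 CH2OH without disturbing C6.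

Step 8
Reactants: 12 tert-butyl (2E)-4-[(3aS,4R,7aR)-7-(hydroxymethyl)-2,2-dimethyl-5-oxo-3a,4,5,7a-tetrahydro-1,3-benzodioxol-4-yl]-2-methylbut-2-enoate
Product: 13 tert-butyl (2E)-4-[(3aS,4R,7aR)-7-(hydroxymethyl)-6-iodo-2,2-dimethyl-5-oxo-3a,4,5,7a-tetrahydro-1,3-benzodioxol-4-yl]-2-methylbut-2-enoate
Conditions: I2, pyridine, CH2Cl2, rt, dark
Reagents that add atoms: iodine II
Why: Johnson α-iodination (pyridine conjugate addition, iodination, elimination) halogenates C2 of the enone; the reaction is slow on this β,β-disubstituted enone, but the free alcohol and the enoate are untouched by the weakly basic medium.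

Step 9
Reactants: 14 (R)-2-methyloxirane ((R)-propylene oxide); 15 but-3-en-1-ylmagnesium bromide
Product: 16 (2R)-hept-6-en-2-ol
Conditions: CuI (10 mol %), THF, −30 → 0 °C; aq. NH4Cl
Reagents that add atoms: none
Why: Copper-catalysed Grignard opening of the epoxide at the unsubstituted carbon leaves the bought (R)-stereocentre untouched.

Step 10
Reactants: 16 (2R)-hept-6-en-2-ol; 17 2-ethenyl-4,4,5,5-tetramethyl-1,3,2-dioxaborolane (vinylboronic acid pinacol ester)
Product: 18 (2R,6E)-7-(4,4,5,5-tetramethyl-1,3,2-dioxaborolan-2-yl)hept-6-en-2-ol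
Conditions: Grubbs II (3 mol %), 17 (2 equiv), CH2Cl2, 40 °C
Reagents that add atoms: none
Why: Olefin cross-metathesis with the vinyl boronate gives the (E)-alkenyl pinacol boronate and tolerates the free secondary alcohol.

Step 11
Reactants: 13 (the α-iodoenone above); 18 (2R,6E)-7-(4,4,5,5-tetramethyl-1,3,2-dioxaborolan-2-yl)hept-6-en-2-ol
Product: 19 tert-butyl (2E)-4-[(3aS,4R,7aR)-7-(hydroxymethyl)-6-[(1E,6R)-6-hydroxyhept-1-en-1-yl]-2,2-dimethyl-5-oxo-3a,4,5,7a-tetrahydro-1,3-benzodioxol-4-yl]-2-methylbut-2-enoate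
Conditions: Pd(dppf)Cl2 (5 mol %), AsPh3, Ag2O, THF/H2O (8:1), rt
Reagents that add atoms: none
Why: Suzuki–Miyaura coupling of the α-iodoenone with the alkenyl boronate retains the (E)-geometry, and the silver(I) oxide promoter keeps the medium near neutral so C6 (α to the ketone) and O-5 (β to it) survive.

Step 12
Reactants: 19 (the coupled acetonide tert-butyl ester above)
Product: 20 pestallic acid I, (2E)-4-[(1R,2S,3R)-2,3-dihydroxy-4-(hydroxymethyl)-5-[(1E,6R)-6-hydroxyhept-1-en-1-yl]-6-oxocyclohex-4-en-1-yl]-2-methylbut-2-enoic acid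
Conditions: TFA/H2O (9:1), 0 °C → rt; evaporate, C18 chromatography
Reagents that add atoms: none
Why: Aqueous trifluoroacetic acid hydrolyses the acetonide and cleaves the tert-butyl ester (AAL1) in one operation without breaking any bond to a stereocentre, giving the target.

## Compound list

1 | (1S,2S)-3-bromocyclohexa-3,5-diene-1,2-diol | O[C@H]1C=CC=C(Br)[C@H]1O | starting material
2 | (3aS,7aS)-4-bromo-2,2-dimethyl-3a,7a-dihydro-1,3-benzodioxole | C1=CC=C(Br)[C@H]2OC(C)(C)O[C@@H]12 | intermediate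
3 | (3aS,5aR,6aR,6bS)-4-bromo-2,2-dimethyl-3a,5a,6a,6b-tetrahydrooxireno[2',3':3,4]benzo[1,2-d][1,3]dioxole | BrC1=C[C@H]2O[C@H]2[C@@H]2OC(C)(C)O[C@H]12 | intermediate
4 | prop-2-en-1-ol | C=CCO | starting material
5 | (3aS,4R,5S,7aS)-7-bromo-2,2-dimethyl-5-(prop-2-en-1-yloxy)-3a,4,5,7a-tetrahydro-1,3-benzodioxol-4-ol | BrC1=C[C@H](OCC=C)[C@@H](O)[C@@H]2OC(C)(C)O[C@H]12 | intermediate
6 | (3aS,7aS)-4-bromo-2,2-dimethyl-6-(prop-2-en-1-yloxy)-3a,7a-dihydro-1,3-benzodioxole | BrC1=CC(OCC=C)=C[C@@H]2OC(C)(C)O[C@H]12 | intermediate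
7 | (3aS,4S,7aS)-7-bromo-2,2-dimethyl-4-(prop-2-en-1-yl)-3a,7a-dihydro-1,3-benzodioxol-5(4H)-one | C=CC[C@@H]1C(=O)C=C(Br)[C@H]2OC(C)(C)O[C@@H]12 | intermediate
8 | lithium (3aS,7aS)-7-bromo-2,2-dimethyl-4-(prop-2-en-1-yl)-3a,7a-dihydro-1,3-benzodioxol-5-olate | C=CCC1=C([O-])C=C(Br)[C@H]2OC(C)(C)O[C@@H]12.[Li+] | intermediate
9 | (3aS,4R,7aS)-7-bromo-2,2-dimethyl-4-(prop-2-en-1-yl)-3a,7a-dihydro-1,3-benzodioxol-5(4H)-one | C=CC[C@H]1C(=O)C=C(Br)[C@H]2OC(C)(C)O[C@@H]12 | intermediate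
10 | tert-butyl 2-methylprop-2-enoate | CC(=C)C(=O)OC(C)(C)C | starting material
11 | tert-butyl (2E)-4-[(3aS,4R,7aS)-7-bromo-2,2-dimethyl-5-oxo-3a,4,5,7a-tetrahydro-1,3-benzodioxol-4-yl]-2-methylbut-2-enoate | C/C(=C\C[C@H]1C(=O)C=C(Br)[C@H]2OC(C)(C)O[C@@H]12)C(=O)OC(C)(C)C | intermediate
12 | tert-butyl (2E)-4-[(3aS,4R,7aR)-7-(hydroxymethyl)-2,2-dimethyl-5-oxo-3a,4,5,7a-tetrahydro-1,3-benzodioxol-4-yl]-2-methylbut-2-enoate | C/C(=C\C[C@H]1C(=O)C=C(CO)[C@H]2OC(C)(C)O[C@@H]12)C(=O)OC(C)(C)C | intermediate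
13 | tert-butyl (2E)-4-[(3aS,4R,7aR)-7-(hydroxymethyl)-6-iodo-2,2-dimethyl-5-oxo-3a,4,5,7a-tetrahydro-1,3-benzodioxol-4-yl]-2-methylbut-2-enoate | C/C(=C\C[C@H]1C(=O)C(I)=C(CO)[C@H]2OC(C)(C)O[C@@H]12)C(=O)OC(C)(C)C | intermediate
14 | (R)-2-methyloxirane | C[C@@H]1CO1 | starting material
15 | but-3-en-1-ylmagnesium bromide | C=CCC[Mg]Br | starting material
16 | (2R)-hept-6-en-2-ol | C[C@@H](O)CCCC=C | intermediate
17 | 2-ethenyl-4,4,5,5-tetramethyl-1,3,2-dioxaborolane | C=CB1OC(C)(C)C(C)(C)O1 | starting material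
18 | (2R,6E)-7-(4,4,5,5-tetramethyl-1,3,2-dioxaborolan-2-yl)hept-6-en-2-ol | C[C@@H](O)CCC/C=C/B1OC(C)(C)C(C)(C)O1 | intermediate
19 | tert-butyl (2E)-4-[(3aS,4R,7aR)-7-(hydroxymethyl)-6-[(1E,6R)-6-hydroxyhept-1-en-1-yl]-2,2-dimethyl-5-oxo-3a,4,5,7a-tetrahydro-1,3-benzodioxol-4-yl]-2-methylbut-2-enoate | C/C(=C\C[C@H]1C(=O)C(/C=C/CCC[C@@H](C)O)=C(CO)[C@H]2OC(C)(C)O[C@@H]12)C(=O)OC(C)(C)C | intermediate
20 | pestallic acid I, (2E)-4-[(1R,2S,3R)-2,3-dihydroxy-4-(hydroxymethyl)-5-[(1E,6R)-6-hydroxyhept-1-en-1-yl]-6-oxocyclohex-4-en-1-yl]-2-methylbut-2-enoic acid | C/C(=C\C[C@H]1C(=O)C(/C=C/CCC[C@@H](C)O)=C(CO)[C@@H](O)[C@H]1O)C(=O)O | target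

## Step count and risks

Total steps: 12. Longest linear sequence: 10 (steps 1–8, 11, 12).

Step 5 is the most likely to fail. The kinetic protonation is contra-steric, its selectivity may be modest, and the enolate can lose the β-oxygen at C5. The fallback sets out from 7 and fixes C6 by radical hydrogen-atom transfer instead of ionic protonation. LiHMDS/TMSCl (THF, −78 °C) gives the silyl dienol ether {[(3aS,7aS)-4-bromo-2,2-dimethyl-7-(prop-2-en-1-yl)-3a,7a-dihydro-1,3-benzodioxol-6-yl]oxy}trimethylsilane F3. PhSeCl (CH2Cl2, −78 °C) then selenenylates C6 from the convex face to give the quaternary selenide (3aR,4S,7aS)-7-bromo-2,2-dimethyl-4-(phenylselanyl)-4-(prop-2-en-1-yl)-3a,7a-dihydro-1,3-benzodioxol-5(4H)-one F4. Bu3SnH/Et3B (PhMe, −78 °C) cleaves the C–Se bond and delivers H from the convex face, coming back to the route at 9.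

Step 4 is the second risk. The Burgess elimination could go towards the ring-fusion hydrogen, and dienyl ether 6 is acid- and heat-sensitive. The fallback sets out from 2 and replaces steps 2–4 by an enolate alkylation. Diimide (potassium azodicarboxylate, AcOH, MeOH, 0 °C) saturates the distal alkene to give (3aS,7aS)-4-bromo-2,2-dimethyl-3a,6,7,7a-tetrahydro-1,3-benzodioxole F1. CrO3·3,5-dimethylpyrazole (CH2Cl2, −20 °C) oxidises the allylic CH2 to the β-bromoenone (3aS,7aS)-7-bromo-2,2-dimethyl-3a,7a-dihydro-1,3-benzodioxol-5(4H)-one F2. LDA then allyl bromide (THF, −78 °C) alkylates C6 anti to the acetonide, coming back to the route at 7.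

Step 12 is the third risk. The strongly acidic one-pot unmasking may dehydrate or aromatise the β-hydroxy ketone or epimerise C6. The fallback sets out from 19 and unmasks in two orthogonal, milder stages. TMSOTf/2,6-lutidine (CH2Cl2, 0 °C) turns the tert-butyl ester into a silyl ester that is hydrolysed on work-up to (2E)-4-[(3aS,4R,7aR)-7-(hydroxymethyl)-6-[(1E,6R)-6-hydroxyhept-1-en-1-yl]-2,2-dimethyl-5-oxo-3a,4,5,7a-tetrahydro-1,3-benzodioxol-4-yl]-2-methylbut-2-enoic acid F5, with the acetonide intact. Dowex 50W (H+) in MeOH/H2O at rt then removes the acetonide, arriving at 20.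

## Further compounds

F1 | step 4 | (3aS,7aS)-4-bromo-2,2-dimethyl-3a,6,7,7a-tetrahydro-1,3-benzodioxole | C1CC=C(Br)[C@H]2OC(C)(C)O[C@@H]12
F2 | step 4 | (3aS,7aS)-7-bromo-2,2-dimethyl-3a,7a-dihydro-1,3-benzodioxol-5(4H)-one | C1C(=O)C=C(Br)[C@H]2OC(C)(C)O[C@@H]12
F3 | step 5 | {[(3aS,7aS)-4-bromo-2,2-dimethyl-7-(prop-2-en-1-yl)-3a,7a-dihydro-1,3-benzodioxol-6-yl]oxy}trimethylsilane | C=CCC1=C(O[Si](C)(C)C)C=C(Br)[C@H]2OC(C)(C)O[C@@H]12
F4 | step 5 | (3aR,4S,7aS)-7-bromo-2,2-dimethyl-4-(phenylselanyl)-4-(prop-2-en-1-yl)-3a,7a-dihydro-1,3-benzodioxol-5(4H)-one | C=CC[C@@]1([Se]c2ccccc2)C(=O)C=C(Br)[C@H]2OC(C)(C)O[C@@H]12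
F5 | step 12 | (2E)-4-[(3aS,4R,7aR)-7-(hydroxymethyl)-6-[(1E,6R)-6-hydroxyhept-1-en-1-yl]-2,2-dimethyl-5-oxo-3a,4,5,7a-tetrahydro-1,3-benzodioxol-4-yl]-2-methylbut-2-enoic acid | C/C(=C\C[C@H]1C(=O)C(/C=C/CCC[C@@H](C)O)=C(CO)[C@H]2OC(C)(C)O[C@@H]12)C(=O)O
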